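**Retrosynthetic overview**
1. The only ring, the 42-membered lactone, is closed last but one by macrolactonisation (O–C1) of seco acid 77. The (2E,4Z)-dienoate is grown late from a C5 aldehyde (Still–Gennari, then stabilised Wittig).
2. C19–C20: acetylide addition of fragment ME (C20–C50) to the C19 aldehyde of fragment W (C5–C19), then ynone transfer hydrogenation and semi-hydrogenation give the 19-hydroxy-20Z unit.
3. C38=C39: Z-selective Wittig between fragment M (C20–C38 phosphonium salt) and fragment E (C39–C50 aldehyde).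
4. Fragment W: two-directional iridium-catalysed allylation from propane-1,3-diol (C2-symmetric all-anti polyol), ends differentiated once. Fragment M: iterative allylation/hydroformylation.
5. Fragment E: a ketoreductase sets C49, and a second ketoreductase (dynamic reductive kinetic resolution) sets C41/C42; C43 follows by 1,3-syn reduction.

Assumption: the SMILES is read as 2E,4Z,20Z,38Z and 7S,9R,11S,13R,15S,17R,18R,19R,23R,27R,31R,41S,42S,43R,49R; ligand, acid and enzyme antipodes named are those expected to give the stated products (the mirror-image catalyst is used if a batch shows the opposite sense); locants C1–C50 are those of the target chain (C1 lactone carbonyl, C41 lactone carbinol, C50 terminal methyl); TBS = tert-butyldimethylsilyl, PMB = 4-methoxybenzyl, Piv = pivaloyl.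

**Fragment W (C5–C19)**

Step 1
Reactants: 1 propane-1,3-diol; 2 allyl acetate
Product: 4 (4S,6S)-nona-1,8-diene-4,6-diol, via mono-allyl diol 3 (not isolated)
Conditions: [Ir(cod)Cl]2 (5 mol%), (S)-Cl,MeO-BIPHEP (10 mol%), 4-chloro-3-nitrobenzoic acid (20 mol%), Cs2CO3 (40 mol%), 2 (10 equiv), 1,4-dioxane, 90 °C
Reagents that add atoms: none
Why: Krische two-directional transfer-hydrogenative allylation; the chiral cyclometallated iridium catalyst sets C11 and C13 (the first stereocentres) under catalyst control and gives the C2-symmetric anti diol.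

Step 2
Reactants: 4 (4S,6S)-nona-1,8-diene-4,6-diol
Product: 5 (4S,6S)-4,6-diallyl-2,2-dimethyl-1,3-dioxane
Conditions: 2,2-dimethoxypropane, PPTS (cat.), CH2Cl2, rt
Reagents that add atoms: 2,2-dimethoxypropane, COC(C)(C)OC
Why: Acid-catalysed transketalisation (acetonide formation) protects the anti-1,3-diol without touching a stereocentre.

Step 3
Reactants: 5 (4S,6S)-4,6-diallyl-2,2-dimethyl-1,3-dioxane
Product: 8 2,2'-[(4S,6S)-2,2-dimethyl-1,3-dioxane-4,6-diyl]diethanol (C9–C15 diol), via bis-ozonide 6 (not isolated), via dialdehyde 7 (not isolated)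
Conditions: O3, CH2Cl2, −78 °C; then NaBH4, MeOH, −78 °C → rt
Reagents that add atoms: ozone, [O-][O+]=O
Why: Ozonolysis with reductive borohydride work-up shortens both allyl arms to primary alcohols, ready for the next two-directional allylation.

Step 4
Reactants: 8 C9–C15 diol; 2 allyl acetate
Product: 10 (2R,2'R)-1,1'-[(4S,6S)-2,2-dimethyl-1,3-dioxane-4,6-diyl]bis(pent-4-en-2-ol), via mono-allyl adduct 9 (not isolated)
Conditions: [Ir(cod)Cl]2 (5 mol%), (R)-Cl,MeO-BIPHEP (10 mol%), 4-chloro-3-nitrobenzoic acid (20 mol%), Cs2CO3 (40 mol%), 2 (10 equiv), 1,4-dioxane, 90 °C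
Reagents that add atoms: none
Why: Second Krische double allylation; the (R)-ligand sets C9 and C15 anti to C11/C13 by catalyst control.

Step 5
Reactants: 10 diene diol
Product: 11 C6–C18 diene (9,15-bis-OTBS; 11,13-acetonide)
Conditions: TBSCl, imidazole, DMF, rt
Reagents that add atoms: tert-butyldimethylsilyl chloride, CC(C)(C)[Si](C)(C)Cl
Why: Standard silylation of two unhindered secondary alcohols.

Step 6
Reactants: 11 C6–C18 diene
Product: 14 C7–C17 diol (9,15-bis-OTBS; 11,13-acetonide), via bis-ozonide 12 (not isolated), via dialdehyde 13 (not isolated)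
Conditions: O3, CH2Cl2, −78 °C; then NaBH4, MeOH, −78 °C → rt
Reagents that add atoms: ozone, [O-][O+]=O
Why: Ozonolysis with reductive work-up gives the C2-symmetric diol whose two ends are homotopic.

Step 7
Reactants: 14 C7–C17 diol
Product: 15 C7–C17 mono-benzyl ether (7-OH; 17-OBn)
Conditions: Ag2O (1.5 equiv), BnBr (1.1 equiv), CH2Cl2, rt; recovered diol and bis-ether are recycled
Reagents that add atoms: benzyl bromide, BrCc1ccccc1
Why: Silver-oxide-mediated Williamson mono-benzylation; because the ends are homotopic only one mono-ether can form, and the non-basic conditions avoid silyl migration.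

Step 8
Reactants: 15 mono-benzyl ether; 2 allyl acetate
Product: 16 C4–C17 homoallylic alcohol (7-OH; 17-OBn)
Conditions: [Ir(cod)Cl]2 (2.5 mol%), (S)-Cl,MeO-BIPHEP (5 mol%), 4-chloro-3-nitrobenzoic acid (10 mol%), Cs2CO3 (20 mol%), THF, 100 °C
Reagents that add atoms: none
Why: Krische allylation from the alcohol oxidation level; the (S)-ligand sets C7 (S), anti to C9.

Step 9
Reactants: 16 homoallylic alcohol
Product: 17 C4–C17 alkene (7,9,15-tris-OTBS; 17-OBn)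
Conditions: TBSCl, imidazole, DMF, rt
Reagents that add atoms: tert-butyldimethylsilyl chloride, CC(C)(C)[Si](C)(C)Cl
Why: Standard silylation of the new secondary alcohol.

Step 10
Reactants: 17 C4–C17 alkene
Product: 20 C5–C17 alcohol (5-OH; 17-OBn), via ozonide 18 (not isolated), via aldehyde 19 (not isolated)
Conditions: O3, CH2Cl2, −78 °C (stopped at first blue colour); then NaBH4, MeOH, −78 °C → rt
Reagents that add atoms: ozone, [O-][O+]=O
Why: Ozonolysis with reductive work-up turns the allyl group into the C5 primary alcohol while the benzyl ether survives brief exposure.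

Step 11
Reactants: 20 C5 alcohol
Product: 21 C5–C17 pivalate (5-OPiv; 17-OBn)
Conditions: PivCl, pyridine, DMAP (cat.), CH2Cl2, 0 °C → rt
Reagents that add atoms: pivaloyl chloride, CC(C)(C)C(Cl)=O
Why: Acylation gives an ester with no α-hydrogen that tolerates bases and organolithiums and is later removed reductively.

Step 12
Reactants: 21 pivalate benzyl ether
Product: 22 C5–C17 alcohol (5-OPiv; 17-OH)
Conditions: H2 (1 atm), Pd/C (10%), EtOAc, rt
Reagents that add atoms: none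
Why: Hydrogenolysis of the benzyl ether; no alkene is present at this stage and silyl ethers, acetonide and pivalate are inert in ethyl acetate.

Step 13
Reactants: 22 C17 alcohol
Product: 23 C5–C17 aldehyde (5-OPiv; C17 CHO)
Conditions: Dess–Martin periodinane, NaHCO3, CH2Cl2, 0 °C → rt
Reagents that add atoms: none
Why: Buffered Dess–Martin oxidation gives the β-silyloxy aldehyde without elimination.

Step 14
Reactants: 23 C17 aldehyde; 24 (E)-crotylboronic acid pinacol ester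
Product: 25 C5–C20 anti-homoallylic alcohol (17-OH; 18-Me)
Conditions: (S)-TRIP phosphoric acid (5 mol%), 4 Å MS, toluene, −30 °C; aq. NaHCO3
Reagents that add atoms: none
Why: Chiral-phosphoric-acid-catalysed crotylboration; the closed chair transition state of the (E)-boronate gives 17,18-anti and the catalyst selects the aldehyde face, giving C17 (R) anti to C15.

Step 15
Reactants: 25 anti-homoallylic alcohol
Product: 26 C5–C20 alkene (17-OTBS)
Conditions: TBSOTf, 2,6-lutidine, CH2Cl2, −78 → 0 °C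
Reagents that add atoms: tert-butyldimethylsilyl triflate, CC(C)(C)[Si](C)(C)OS(=O)(=O)C(F)(F)F
Why: The silyl triflate silylates the hindered secondary alcohol under buffered conditions.

Step 16
Reactants: 26 C5–C20 alkene
Product: 28 fragment W aldehyde (C5–C19; C19 CHO), via ozonide 27 (not isolated)
Conditions: O3, CH2Cl2, −78 °C; then PPh3, −78 °C → rt
Reagents that add atoms: ozone, [O-][O+]=O
Why: Ozonolysis with neutral phosphine work-up unveils the α-methyl aldehyde without epimerising C18.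

**Fragment M (C20–C38)**

Step 17
Reactants: 29 8-chlorooctan-1-ol; 2 allyl acetate
Product: 30 (4R)-11-chloroundec-1-en-4-ol
Conditions: [Ir(cod)Cl]2 (2.5 mol%), (S)-Cl,MeO-BIPHEP (5 mol%), 4-chloro-3-nitrobenzoic acid (10 mol%), Cs2CO3 (20 mol%), THF, 100 °C
Reagents that add atoms: none
Why: Krische allylation sets C31 (R) by catalyst control; the primary chloride is inert.

Step 18
Reactants: 30 (4R)-11-chloroundec-1-en-4-ol
Product: 31 TBS ether of 30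
Conditions: TBSCl, imidazole, DMF, rt
Reagents that add atoms: tert-butyldimethylsilyl chloride, CC(C)(C)[Si](C)(C)Cl
Why: Standard silylation.

Step 19
Reactants: 31 TBS ether
Product: 32 C27–C38 aldehyde (31-OTBS; 38-Cl)
Conditions: CO/H2 (1:1, 10 bar), Rh(acac)(CO)2 (1 mol%), BIPHEPHOS (3 mol%), toluene, 60 °C
Reagents that add atoms: carbon monoxide, [C-]#[O+]
Why: Linear-selective rhodium-catalysed hydroformylation (wide-bite-angle bisphosphite) adds C27 and gives the 1,5-spacing directly.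

Step 20
Reactants: 32 C27 aldehyde; 2 allyl acetate
Product: 33 C24–C38 homoallylic alcohol (27-OH; 31-OTBS)
Conditions: [Ir(cod)Cl]2 (2.5 mol%), (S)-Cl,MeO-BIPHEP (5 mol%), 4-chloro-3-nitrobenzoic acid (10 mol%), Cs2CO3 (20 mol%), i-PrOH (2 equiv), THF, 100 °C
Reagents that add atoms: none
Why: Krische allylation from the aldehyde oxidation level (isopropanol as reductant) sets C27 (R) by catalyst control; the remote C31 centre has no influence.

Step 21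
Reactants: 33 homoallylic alcohol
Product: 34 C24–C38 alkene (27,31-bis-OTBS)
Conditions: TBSCl, imidazole, DMF, rt
Reagents that add atoms: tert-butyldimethylsilyl chloride, CC(C)(C)[Si](C)(C)Cl
Why: Standard silylation.

Step 22
Reactants: 34 alkene
Product: 35 C23–C38 aldehyde (27,31-bis-OTBS)
Conditions: CO/H2 (1:1, 10 bar), Rh(acac)(CO)2 (1 mol%), BIPHEPHOS (3 mol%), toluene, 60 °C
Reagents that add atoms: carbon monoxide, [C-]#[O+]
Why: Second linear-selective hydroformylation adds C23.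

Step 23
Reactants: 35 C23 aldehyde; 2 allyl acetate
Product: 36 C20–C38 homoallylic alcohol (23-OH)
Conditions: [Ir(cod)Cl]2 (2.5 mol%), (S)-Cl,MeO-BIPHEP (5 mol%), 4-chloro-3-nitrobenzoic acid (10 mol%), Cs2CO3 (20 mol%), i-PrOH (2 equiv), THF, 100 °C
Reagents that add atoms: none
Why: Third Krische allylation sets C23 (R) by catalyst control.

Step 24
Reactants: 36 homoallylic alcohol
Product: 37 C20–C38 alkene (23,27,31-tris-OTBS)
Conditions: TBSCl, imidazole, DMF, rt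
Reagents that add atoms: tert-butyldimethylsilyl chloride, CC(C)(C)[Si](C)(C)Cl
Why: Standard silylation.

Step 25
Reactants: 37 alkene
Product: 39 C21–C38 aldehyde, via ozonide 38 (not isolated)
Conditions: O3, CH2Cl2, −78 °C; then PPh3, −78 °C → rt
Reagents that add atoms: ozone, [O-][O+]=O
Why: Ozonolysis with phosphine work-up gives the β-silyloxy aldehyde at C21.

Step 26
Reactants: 39 C21 aldehyde
Product: 40 C20–C38 alkyne chloride
Conditions: dimethyl (1-diazo-2-oxopropyl)phosphonate, K2CO3, MeOH, 0 °C → rt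
Reagents that add atoms: dimethyl (1-diazo-2-oxopropyl)phosphonate, COP(=O)(OC)C(=[N+]=[N-])C(C)=O
Why: Ohira–Bestmann (Seyferth–Gilbert) homologation turns the aldehyde into the terminal alkyne C20≡C21 under mild base.

Step 27
Reactants: 40 alkyne chloride
Product: 41 C20–C38 alkyne iodide
Conditions: NaI (5 equiv), acetone, reflux
Reagents that add atoms: sodium iodide, [Na+].[I-]
Why: Finkelstein halide exchange, driven by precipitation of NaCl.

Step 28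
Reactants: 41 alkyne iodide
Product: 42 fragment M phosphonium iodide
Conditions: PPh3 (3 equiv), i-Pr2NEt (0.1 equiv), MeCN, 80 °C
Reagents that add atoms: triphenylphosphine, c1ccc(cc1)P(c1ccccc1)c1ccccc1
Why: SN2 quaternisation of the primary iodide; the amine buffer protects the silyl ethers from traces of HI.

**Fragment E (C39–C50)**

Step 29
Reactants: 43 7-bromoheptan-2-one
Product: 44 (2R)-7-bromoheptan-2-ol
Conditions: (R)-selective NADPH-dependent ketoreductase (alcohol dehydrogenase class), NADP+ (cat.), i-PrOH (10 vol%), MgCl2 (1 mM), phosphate buffer pH 7.0, 30 °C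
Reagents that add atoms: none
Why: Ketoreductase (anti-Prelog alcohol dehydrogenase) reduction of a methyl ketone sets C49 (R) in >99% ee, with isopropanol recycling the cofactor.

Step 30
Reactants: 44 (2R)-7-bromoheptan-2-ol
Product: 45 (R)-[(7-bromoheptan-2-yl)oxy](tert-butyl)dimethylsilane
Conditions: TBSCl, imidazole, CH2Cl2, rt
Reagents that add atoms: tert-butyldimethylsilyl chloride, CC(C)(C)[Si](C)(C)Cl
Why: Standard silylation.

Step 31
Reactants: 46 3-[(4-methoxybenzyl)oxy]propan-1-ol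
Product: 47 3-[(4-methoxybenzyl)oxy]propanal
Conditions: Dess–Martin periodinane, NaHCO3, CH2Cl2, 0 °C → rt
Reagents that add atoms: none
Why: Mild Dess–Martin oxidation of a primary alcohol.

Step 32
Reactants: 48 ethyl propanoate; 47 3-[(4-methoxybenzyl)oxy]propanal
Product: 50 ethyl 3-hydroxy-5-[(4-methoxybenzyl)oxy]-2-methylpentanoate (stereoisomer mixture), via lithium enolate 49 (not isolated)
Conditions: LiN(i-Pr)2, THF, −78 °C; then 47, −78 °C; aq. NH4Cl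
Reagents that add atoms: none
Why: Lithium ester-enolate aldol addition builds C41–C43; its stereochemistry is irrelevant because both centres are erased or reset in the next two steps.

Step 33
Reactants: 50 hydroxy ester mixture
Product: 51 ethyl 5-[(4-methoxybenzyl)oxy]-2-methyl-3-oxopentanoate
Conditions: Dess–Martin periodinane, NaHCO3, CH2Cl2, rt
Reagents that add atoms: none
Why: Dess–Martin oxidation gives the configurationally labile α-methyl β-keto ester.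

Step 34
Reactants: 51 β-keto ester
Product: 52 ethyl (2R,3S)-3-hydroxy-5-[(4-methoxybenzyl)oxy]-2-methylpentanoate
Conditions: (2R,3S)-selective NADPH-dependent ketoreductase (from a panel screen), NADP+ (cat.), i-PrOH (10 vol%), DMSO (5 vol%), phosphate buffer pH 7.0, 30 °C
Reagents that add atoms: none
Why: Ketoreductase-catalysed dynamic reductive kinetic resolution; the α-centre racemises through the enol while the enzyme reduces one enantiomer on one face, setting C41 (S) and the 41,42-syn C42 centre together.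

Step 35
Reactants: 52 syn hydroxy ester
Product: 53 (2R,3S)-3-hydroxy-N-methoxy-5-[(4-methoxybenzyl)oxy]-N,2-dimethylpentanamide
Conditions: MeNH(OMe)·HCl, i-PrMgCl, THF, −20 → 0 °C
Reagents that add atoms: N,O-dimethylhydroxylamine hydrochloride, CNOC.Cl
Why: Aminolysis of the ester by the magnesium amide (Weinreb amide formation) proceeds without protecting the hydroxyl and without epimerisation.

Step 36
Reactants: 45 silyl ether bromide; 53 Weinreb amide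
Product: 55 C39–C50 β-hydroxy ketone (39-OPMB; 41-OH; C43 ketone; 49-OTBS), via Grignard reagent 54 (not isolated)
Conditions: Mg, THF, 40 °C (3.3 equiv of 45); then 53, THF, 0 °C; aq. NH4Cl
Reagents that add atoms: none
Why: Grignard addition to the Weinreb amide stops at the ketone through the chelated tetrahedral intermediate, with one equivalent consumed by the free hydroxyl.

Step 37
Reactants: 55 β-hydroxy ketone
Product: 57 C39–C50 syn,syn-diol (41,43-diol), via diethylboron chelate 56 (not isolated)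
Conditions: Et2BOMe, THF/MeOH (4:1), −78 °C; NaBH4, −78 °C; AcOH, then MeOH co-evaporation
Reagents that add atoms: none
Why: Narasaka–Prasad reduction; external hydride attacks the six-membered boron chelate axially and gives the 1,3-syn diol, setting C43 (R).

Step 38
Reactants: 57 syn,syn-diol
Product: 58 C39/C41 p-methoxybenzylidene acetal (43-OH free)
Conditions: DDQ (1.2 equiv), 4 Å MS, CH2Cl2, 0 °C
Reagents that add atoms: none
Why: Anhydrous DDQ oxidation of the PMB ether gives an oxocarbenium ion that is trapped by the 1,3-related C41 hydroxyl as the six-membered acetal, which distinguishes C41–OH from C43–OH.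

Step 39
Reactants: 58 acetal alcohol
Product: 59 acetal TBS ether (43-OTBS)
Conditions: TBSOTf, 2,6-lutidine, CH2Cl2, −78 → 0 °C
Reagents that add atoms: tert-butyldimethylsilyl triflate, CC(C)(C)[Si](C)(C)OS(=O)(=O)C(F)(F)F
Why: Silylation of the hindered C43 alcohol under buffered conditions.

Step 40
Reactants: 59 acetal TBS ether
Product: 60 C39–C50 alcohol (39-OH; 41-OPMB; 43,49-bis-OTBS)
Conditions: i-Bu2AlH (3 equiv), CH2Cl2, −78 → 0 °C; Rochelle salt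
Reagents that add atoms: none
Why: Regioselective reductive opening of the benzylidene acetal; aluminium coordinates the less hindered oxygen, so the PMB group ends on the secondary C41 oxygen and C39 is freed.

Step 41
Reactants: 60 C39 alcohol
Product: 61 fragment E aldehyde (C39 CHO)
Conditions: Dess–Martin periodinane, NaHCO3, CH2Cl2, 0 °C → rt
Reagents that add atoms: none
Why: Buffered Dess–Martin oxidation gives the β-alkoxy aldehyde without elimination.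

**Fragment union and endgame**

Step 42
Reactants: 42 fragment M phosphonium iodide; 61 fragment E aldehyde
Product: 63 fragment ME alkyne (C20–C50; 38Z), via phosphonium ylide 62 (not isolated)
Conditions: NaN(SiMe3)2 (1.0 equiv), THF, −78 °C; then 61, −78 °C → rt
Reagents that add atoms: none
Why: Salt-free Wittig reaction of a non-stabilised ylide gives the 38Z alkene under kinetic control; the phosphonium C–H is far more acidic than the alkyne C–H, so one equivalent of base forms only the ylide.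

Step 43
Reactants: 63 fragment ME alkyne; 28 fragment W aldehyde
Product: 65 C5–C50 propargylic alcohol (C19 epimer mixture), via lithium acetylide 64 (not isolated)
Conditions: n-BuLi (1.0 equiv), THF, −78 °C; then 28, −78 °C; aq. NH4Cl
Reagents that add atoms: none
Why: Lithium acetylide 1,2-addition to the aldehyde forms C19–C20; the pivalate is untouched at −78 °C and the C19 configuration is corrected in the next two steps.

Step 44
Reactants: 65 propargylic alcohol mixture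
Product: 66 C5–C50 ynone (C19 ketone)
Conditions: Dess–Martin periodinane, NaHCO3, CH2Cl2, 0 °C → rt
Reagents that add atoms: none
Why: Dess–Martin oxidation converges both epimers to one ynone.

Step 45
Reactants: 66 ynone
Product: 67 C5–C50 (19S)-propargylic alcohol
Conditions: Ru[(S,S)-TsDPEN](p-cymene) (5 mol%), i-PrOH, rt
Reagents that add atoms: none
Why: Noyori asymmetric transfer hydrogenation of the ynone under base-free conditions sets C19 by catalyst control (the alkynyl group takes the place of the aryl group) without epimerising C18.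

Step 46
Reactants: 67 propargylic alcohol
Product: 68 C5–C50 (20Z)-allylic alcohol
Conditions: H2 (1 atm), Pd/CaCO3 poisoned with Pb(OAc)2 (Lindlar catalyst), quinoline, EtOAc, rt
Reagents that add atoms: none
Why: Lindlar syn semi-hydrogenation gives the 20Z alkene and leaves the isolated 38Z alkene and the PMB ether alone.

Step 47
Reactants: 68 allylic alcohol
Product: 69 C19 TBS ether (5-OPiv; 41-OPMB)
Conditions: TBSOTf, 2,6-lutidine, CH2Cl2, −78 → 0 °C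
Reagents that add atoms: tert-butyldimethylsilyl triflate, CC(C)(C)[Si](C)(C)OS(=O)(=O)C(F)(F)F
Why: Silylation of the hindered allylic alcohol under buffered conditions.

Step 48
Reactants: 69 pivalate
Product: 70 C5 alcohol
Conditions: i-Bu2AlH (2.5 equiv), CH2Cl2, −78 °C; Rochelle salt
Reagents that add atoms: none
Why: Reductive cleavage of the only ester in the molecule frees the C5 alcohol under non-basic conditions.

Step 49
Reactants: 70 C5 alcohol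
Product: 71 C5 aldehyde
Conditions: Dess–Martin periodinane, NaHCO3, CH2Cl2, 0 °C → rt
Reagents that add atoms: none
Why: Buffered Dess–Martin oxidation to the β-silyloxy aldehyde.

Step 50
Reactants: 71 C5 aldehyde
Product: 72 C3–C50 ethyl (Z)-enoate
Conditions: ethyl 2-[bis(2,2,2-trifluoroethoxy)phosphoryl]propanoate, KN(SiMe3)2, 18-crown-6, THF, −78 °C
Reagents that add atoms: ethyl 2-[bis(2,2,2-trifluoroethoxy)phosphoryl]propanoate, CCOC(=O)C(C)P(=O)(OCC(F)(F)F)OCC(F)(F)F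
Why: Still–Gennari olefination gives the (Z)-trisubstituted C4=C5 alkene by fast, irreversible elimination from the syn adduct.

Step 51
Reactants: 72 (Z)-enoate
Product: 73 C3–C50 (Z)-allylic alcohol
Conditions: i-Bu2AlH (2.5 equiv), CH2Cl2, −78 °C; Rochelle salt
Reagents that add atoms: none
Why: 1,2-Reduction of the enoate to the allylic alcohol with retention of alkene geometry.

Step 52
Reactants: 73 (Z)-allylic alcohol
Product: 74 C3–C50 (Z)-enal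
Conditions: MnO2 (excess), CH2Cl2, rt
Reagents that add atoms: none
Why: Chemoselective allylic oxidation under neutral conditions keeps the Z geometry.

Step 53
Reactants: 74 (Z)-enal
Product: 75 C1–C50 methyl (2E,4Z)-dienoate (41-OPMB)
Conditions: Ph3P=CHCO2Me, toluene, 40 °C
Reagents that add atoms: methyl (triphenylphosphoranylidene)acetate, COC(=O)C=P(c1ccccc1)(c1ccccc1)c1ccccc1
Why: Wittig reaction with a stabilised ylide gives the 2E alkene under neutral conditions that do not isomerise C4=C5.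

Step 54
Reactants: 75 dienoate PMB ether
Product: 76 C41 alcohol (methyl ester)
Conditions: DDQ, CH2Cl2/pH 7 phosphate buffer (10:1), 0 °C
Reagents that add atoms: none
Why: Oxidative PMB cleavage is selective for the electron-rich benzyl ether over the electron-poor dienoate and the silyl ethers.

Step 55
Reactants: 76 hydroxy ester
Product: 77 seco acid
Conditions: LiOH, THF/MeOH/H2O, rt; then dilute HCl to pH 4, 0 °C
Reagents that add atoms: lithium hydroxide, [Li+].[OH-]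
Why: Saponification of the only ester gives the hydroxy acid; silyl ethers and the acetonide survive.

Step 56
Reactants: 77 seco acid
Product: 79 protected macrolactone (ten TBS ethers; 11,13-acetonide), via mixed anhydride 78 (not isolated)
Conditions: 2,4,6-trichlorobenzoyl chloride, Et3N, THF, rt; then slow addition to DMAP (10 equiv), toluene (0.5 mM), 40 °C
Reagents that add atoms: none
Why: Yamaguchi macrolactonisation; DMAP acyl transfer from the mixed anhydride under high dilution closes the 42-membered ring at the C41 hydroxyl with retention.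

Step 57
Reactants: 79 protected macrolactone
Product: 80 CNP0071908.1
Conditions: 48% aq. HF, MeCN/THF (3:1), 0 °C → rt
Reagents that add atoms: none
Why: Global deprotection; fluoride-assisted acidic cleavage removes all ten TBS ethers and hydrolyses the labile anti-acetonide without acyl migration.

**Compound list**

1 | propane-1,3-diol | OCCCO | starting material
2 | allyl acetate | CC(=O)OCC=C | starting material
3 | (S)-hex-5-ene-1,3-diol (mono-allyl diol) | C=CC[C@H](O)CCO | intermediate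
4 | (4S,6S)-nona-1,8-diene-4,6-diol | C=CC[C@H](O)C[C@@H](O)CC=C | intermediate
5 | (4S,6S)-4,6-diallyl-2,2-dimethyl-1,3-dioxane | C=CC[C@H](OC1(C)C)C[C@@H](O1)CC=C | intermediate
6 | bis-ozonide of 5 (trioxolane carbons as epimer mixture) | C1OOC(O1)C[C@H](OC2(C)C)C[C@@H](O2)CC3OOCO3 | intermediate
7 | dialdehyde from 5 (trans-4,6-bis(2-oxoethyl)-2,2-dimethyl-1,3-dioxane) | O=CC[C@H](OC1(C)C)C[C@@H](O1)CC=O | intermediate
8 | 2,2'-[(4S,6S)-2,2-dimethyl-1,3-dioxane-4,6-diyl]diethanol (C9–C15 diol) | OCC[C@H](OC1(C)C)C[C@@H](O1)CCO | intermediate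
9 | mono-allyl adduct of 8 | C=CC[C@@H](O)C[C@H](OC1(C)C)C[C@@H](O1)CCO | intermediate
10 | (2R,2'R)-1,1'-[(4S,6S)-2,2-dimethyl-1,3-dioxane-4,6-diyl]bis(pent-4-en-2-ol) | C=CC[C@@H](O)C[C@H](OC1(C)C)C[C@@H](O1)C[C@H](O)CC=C | intermediate
11 | C6–C18 diene, 9,15-bis-OTBS, 11,13-acetonide | C=CC[C@@H](O[Si](C)(C)C(C)(C)C)C[C@H](OC1(C)C)C[C@@H](O1)C[C@H](O[Si](C)(C)C(C)(C)C)CC=C | intermediate
12 | bis-ozonide of 11 | C1OOC(O1)C[C@@H](O[Si](C)(C)C(C)(C)C)C[C@H](OC2(C)C)C[C@@H](O2)C[C@H](O[Si](C)(C)C(C)(C)C)CC3OOCO3 | intermediate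
13 | C7,C17-dialdehyde, 9,15-bis-OTBS, 11,13-acetonide | O=CC[C@@H](O[Si](C)(C)C(C)(C)C)C[C@H](OC1(C)C)C[C@@H](O1)C[C@H](O[Si](C)(C)C(C)(C)C)CC=O | intermediate
14 | C7–C17 diol, 9,15-bis-OTBS, 11,13-acetonide | OCC[C@@H](O[Si](C)(C)C(C)(C)C)C[C@H](OC1(C)C)C[C@@H](O1)C[C@H](O[Si](C)(C)C(C)(C)C)CCO | intermediate
15 | C7–C17 mono-benzyl ether (7-OH, 17-OBn) | OCC[C@@H](O[Si](C)(C)C(C)(C)C)C[C@H](OC1(C)C)C[C@@H](O1)C[C@H](O[Si](C)(C)C(C)(C)C)CCOCc1ccccc1 | intermediate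
16 | C4–C17 homoallylic alcohol (7-OH, 17-OBn) | C=CC[C@H](O)C[C@@H](O[Si](C)(C)C(C)(C)C)C[C@H](OC1(C)C)C[C@@H](O1)C[C@H](O[Si](C)(C)C(C)(C)C)CCOCc1ccccc1 | intermediate
17 | C4–C17 alkene, 7,9,15-tris-OTBS, 17-OBn | C=CC[C@H](O[Si](C)(C)C(C)(C)C)C[C@@H](O[Si](C)(C)C(C)(C)C)C[C@H](OC1(C)C)C[C@@H](O1)C[C@H](O[Si](C)(C)C(C)(C)C)CCOCc1ccccc1 | intermediate
18 | ozonide of 17 | C1OOC(O1)C[C@H](O[Si](C)(C)C(C)(C)C)C[C@@H](O[Si](C)(C)C(C)(C)C)C[C@H](OC2(C)C)C[C@@H](O2)C[C@H](O[Si](C)(C)C(C)(C)C)CCOCc1ccccc1 | intermediate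
19 | C5 aldehyde, 17-OBn | O=CC[C@H](O[Si](C)(C)C(C)(C)C)C[C@@H](O[Si](C)(C)C(C)(C)C)C[C@H](OC1(C)C)C[C@@H](O1)C[C@H](O[Si](C)(C)C(C)(C)C)CCOCc1ccccc1 | intermediate
20 | C5–C17 alcohol (5-OH, 17-OBn) | OCC[C@H](O[Si](C)(C)C(C)(C)C)C[C@@H](O[Si](C)(C)C(C)(C)C)C[C@H](OC1(C)C)C[C@@H](O1)C[C@H](O[Si](C)(C)C(C)(C)C)CCOCc1ccccc1 | intermediate
21 | C5–C17 pivalate (5-OPiv, 17-OBn) | CC(C)(C)C(=O)OCC[C@H](O[Si](C)(C)C(C)(C)C)C[C@@H](O[Si](C)(C)C(C)(C)C)C[C@H](OC1(C)C)C[C@@H](O1)C[C@H](O[Si](C)(C)C(C)(C)C)CCOCc1ccccc1 | intermediate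
22 | C5–C17 alcohol (5-OPiv, 17-OH) | CC(C)(C)C(=O)OCC[C@H](O[Si](C)(C)C(C)(C)C)C[C@@H](O[Si](C)(C)C(C)(C)C)C[C@H](OC1(C)C)C[C@@H](O1)C[C@H](O[Si](C)(C)C(C)(C)C)CCO | intermediate
23 | C5–C17 aldehyde (5-OPiv, C17 CHO) | CC(C)(C)C(=O)OCC[C@H](O[Si](C)(C)C(C)(C)C)C[C@@H](O[Si](C)(C)C(C)(C)C)C[C@H](OC1(C)C)C[C@@H](O1)C[C@H](O[Si](C)(C)C(C)(C)C)CC=O | intermediate
24 | (E)-crotylboronic acid pinacol ester | C/C=C/CB1OC(C)(C)C(C)(C)O1 | starting material
25 | C5–C20 anti-homoallylic alcohol (17-OH, 18-Me) | CC(C)(C)C(=O)OCC[C@H](O[Si](C)(C)C(C)(C)C)C[C@@H](O[Si](C)(C)C(C)(C)C)C[C@H](OC1(C)C)C[C@@H](O1)C[C@H](O[Si](C)(C)C(C)(C)C)C[C@@H](O)[C@@H](C)C=C | intermediate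
26 | C5–C20 alkene (17-OTBS) | CC(C)(C)C(=O)OCC[C@H](O[Si](C)(C)C(C)(C)C)C[C@@H](O[Si](C)(C)C(C)(C)C)C[C@H](OC1(C)C)C[C@@H](O1)C[C@H](O[Si](C)(C)C(C)(C)C)C[C@@H](O[Si](C)(C)C(C)(C)C)[C@@H](C)C=C | intermediate
27 | ozonide of 26 | CC(C)(C)C(=O)OCC[C@H](O[Si](C)(C)C(C)(C)C)C[C@@H](O[Si](C)(C)C(C)(C)C)C[C@H](OC1(C)C)C[C@@H](O1)C[C@H](O[Si](C)(C)C(C)(C)C)C[C@@H](O[Si](C)(C)C(C)(C)C)[C@@H](C)C1OOCO1 | intermediate
28 | fragment W aldehyde (C5–C19; 5-OPiv; 7,9,15,17-tetra-OTBS; 11,13-acetonide; 18-Me; C19 CHO) | CC(C)(C)C(=O)OCC[C@H](O[Si](C)(C)C(C)(C)C)C[C@@H](O[Si](C)(C)C(C)(C)C)C[C@H](OC1(C)C)C[C@@H](O1)C[C@H](O[Si](C)(C)C(C)(C)C)C[C@@H](O[Si](C)(C)C(C)(C)C)[C@@H](C)C=O | intermediate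
29 | 8-chlorooctan-1-ol | OCCCCCCCCCl | starting material
30 | (4R)-11-chloroundec-1-en-4-ol | C=CC[C@H](O)CCCCCCCCl | intermediate
31 | TBS ether of 30 | C=CC[C@H](O[Si](C)(C)C(C)(C)C)CCCCCCCCl | intermediate
32 | C27–C38 aldehyde (31-OTBS, 38-Cl) | O=CCCC[C@H](O[Si](C)(C)C(C)(C)C)CCCCCCCCl | intermediate
33 | C24–C38 homoallylic alcohol (27-OH, 31-OTBS) | C=CC[C@H](O)CCC[C@H](O[Si](C)(C)C(C)(C)C)CCCCCCCCl | intermediate
34 | C24–C38 alkene (27,31-bis-OTBS) | C=CC[C@H](O[Si](C)(C)C(C)(C)C)CCC[C@H](O[Si](C)(C)C(C)(C)C)CCCCCCCCl | intermediate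
35 | C23–C38 aldehyde (27,31-bis-OTBS) | O=CCCC[C@H](O[Si](C)(C)C(C)(C)C)CCC[C@H](O[Si](C)(C)C(C)(C)C)CCCCCCCCl | intermediate
36 | C20–C38 homoallylic alcohol (23-OH) | C=CC[C@H](O)CCC[C@H](O[Si](C)(C)C(C)(C)C)CCC[C@H](O[Si](C)(C)C(C)(C)C)CCCCCCCCl | intermediate
37 | C20–C38 alkene (23,27,31-tris-OTBS) | C=CC[C@H](O[Si](C)(C)C(C)(C)C)CCC[C@H](O[Si](C)(C)C(C)(C)C)CCC[C@H](O[Si](C)(C)C(C)(C)C)CCCCCCCCl | intermediate
38 | ozonide of 37 | C1OOC(O1)C[C@H](O[Si](C)(C)C(C)(C)C)CCC[C@H](O[Si](C)(C)C(C)(C)C)CCC[C@H](O[Si](C)(C)C(C)(C)C)CCCCCCCCl | intermediate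
39 | C21–C38 aldehyde | O=CC[C@H](O[Si](C)(C)C(C)(C)C)CCC[C@H](O[Si](C)(C)C(C)(C)C)CCC[C@H](O[Si](C)(C)C(C)(C)C)CCCCCCCCl | intermediate
40 | C20–C38 alkyne chloride | C#CC[C@H](O[Si](C)(C)C(C)(C)C)CCC[C@H](O[Si](C)(C)C(C)(C)C)CCC[C@H](O[Si](C)(C)C(C)(C)C)CCCCCCCCl | intermediate
41 | C20–C38 alkyne iodide | C#CC[C@H](O[Si](C)(C)C(C)(C)C)CCC[C@H](O[Si](C)(C)C(C)(C)C)CCC[C@H](O[Si](C)(C)C(C)(C)C)CCCCCCCI | intermediate
42 | fragment M phosphonium iodide | C#CC[C@H](O[Si](C)(C)C(C)(C)C)CCC[C@H](O[Si](C)(C)C(C)(C)C)CCC[C@H](O[Si](C)(C)C(C)(C)C)CCCCCCC[P+](c1ccccc1)(c1ccccc1)c1ccccc1.[I-] | intermediate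
43 | 7-bromoheptan-2-one | CC(=O)CCCCCBr | starting material
44 | (2R)-7-bromoheptan-2-ol | BrCCCCC[C@@H](C)O | intermediate
45 | (R)-[(7-bromoheptan-2-yl)oxy](tert-butyl)dimethylsilane | BrCCCCC[C@@H](C)O[Si](C)(C)C(C)(C)C | intermediate
46 | 3-[(4-methoxybenzyl)oxy]propan-1-ol | COc1ccc(COCCCO)cc1 | starting material
47 | 3-[(4-methoxybenzyl)oxy]propanal | COc1ccc(COCCC=O)cc1 | intermediate
48 | ethyl propanoate | CCOC(=O)CC | starting material
49 | lithium enolate of ethyl propanoate | [Li]OC(=CC)OCC | intermediate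
50 | ethyl 3-hydroxy-5-[(4-methoxybenzyl)oxy]-2-methylpentanoate (stereoisomer mixture) | CCOC(=O)C(C)C(O)CCOCc1ccc(OC)cc1 | intermediate
51 | ethyl 5-[(4-methoxybenzyl)oxy]-2-methyl-3-oxopentanoate (racemic, labile α-centre) | CCOC(=O)C(C)C(=O)CCOCc1ccc(OC)cc1 | intermediate
52 | ethyl (2R,3S)-3-hydroxy-5-[(4-methoxybenzyl)oxy]-2-methylpentanoate | COc1ccc(COCC[C@H](O)[C@@H](C)C(=O)OCC)cc1 | intermediate
53 | (2R,3S)-3-hydroxy-N-methoxy-5-[(4-methoxybenzyl)oxy]-N,2-dimethylpentanamide | COc1ccc(COCC[C@H](O)[C@@H](C)C(=O)N(C)OC)cc1 | intermediate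
54 | Grignard reagent from 45 | Br[Mg]CCCCC[C@@H](C)O[Si](C)(C)C(C)(C)C | intermediate
55 | (3S,4R,11R)-11-(TBS-oxy)-3-hydroxy-1-(PMB-oxy)-4-methyldodecan-5-one | COc1ccc(COCC[C@H](O)[C@@H](C)C(=O)CCCCC[C@@H](C)O[Si](C)(C)C(C)(C)C)cc1 | intermediate
56 | diethylboron chelate of 55 | COc1ccc(COCC[C@H](OB(CC)CC)[C@@H](C)C(=O)CCCCC[C@@H](C)O[Si](C)(C)C(C)(C)C)cc1 | intermediate
57 | (3S,4S,5R,11R)-11-(TBS-oxy)-1-(PMB-oxy)-4-methyldodecane-3,5-diol | COc1ccc(COCC[C@H](O)[C@@H](C)[C@H](O)CCCCC[C@@H](C)O[Si](C)(C)C(C)(C)C)cc1 | intermediate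
58 | C39/C41 p-methoxybenzylidene acetal (cis-2,4-disubstituted 1,3-dioxane, 43-OH) | COc1ccc(cc1)[C@H]2OCC[C@H](O2)[C@@H](C)[C@H](O)CCCCC[C@@H](C)O[Si](C)(C)C(C)(C)C | intermediate
59 | acetal TBS ether (43-OTBS) | COc1ccc(cc1)[C@H]2OCC[C@H](O2)[C@@H](C)[C@H](O[Si](C)(C)C(C)(C)C)CCCCC[C@@H](C)O[Si](C)(C)C(C)(C)C | intermediate
60 | C39–C50 alcohol (39-OH, 41-OPMB, 43,49-bis-OTBS) | OCC[C@H](OCc1ccc(OC)cc1)[C@@H](C)[C@H](O[Si](C)(C)C(C)(C)C)CCCCC[C@@H](C)O[Si](C)(C)C(C)(C)C | intermediate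
61 | fragment E aldehyde (C39 CHO) | O=CC[C@H](OCc1ccc(OC)cc1)[C@@H](C)[C@H](O[Si](C)(C)C(C)(C)C)CCCCC[C@@H](C)O[Si](C)(C)C(C)(C)C | intermediate
62 | phosphonium ylide from 42 | C#CC[C@H](O[Si](C)(C)C(C)(C)C)CCC[C@H](O[Si](C)(C)C(C)(C)C)CCC[C@H](O[Si](C)(C)C(C)(C)C)CCCCCCC=P(c1ccccc1)(c1ccccc1)c1ccccc1 | intermediate
63 | fragment ME alkyne (C20–C50, 38Z) | C#CC[C@H](O[Si](C)(C)C(C)(C)C)CCC[C@H](O[Si](C)(C)C(C)(C)C)CCC[C@H](O[Si](C)(C)C(C)(C)C)CCCCCC/C=C\C[C@H](OCc1ccc(OC)cc1)[C@@H](C)[C@H](O[Si](C)(C)C(C)(C)C)CCCCC[C@@H](C)O[Si](C)(C)C(C)(C)C | intermediate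
64 | lithium acetylide of 63 | [Li]C#CC[C@H](O[Si](C)(C)C(C)(C)C)CCC[C@H](O[Si](C)(C)C(C)(C)C)CCC[C@H](O[Si](C)(C)C(C)(C)C)CCCCCC/C=C\C[C@H](OCc1ccc(OC)cc1)[C@@H](C)[C@H](O[Si](C)(C)C(C)(C)C)CCCCC[C@@H](C)O[Si](C)(C)C(C)(C)C | intermediate
65 | C5–C50 propargylic alcohol (C19 epimer mixture) | CC(C)(C)C(=O)OCC[C@H](O[Si](C)(C)C(C)(C)C)C[C@@H](O[Si](C)(C)C(C)(C)C)C[C@H](OC1(C)C)C[C@@H](O1)C[C@H](O[Si](C)(C)C(C)(C)C)C[C@@H](O[Si](C)(C)C(C)(C)C)[C@@H](C)C(O)C#CC[C@H](O[Si](C)(C)C(C)(C)C)CCC[C@H](O[Si](C)(C)C(C)(C)C)CCC[C@H](O[Si](C)(C)C(C)(C)C)CCCCCC/C=C\C[C@H](OCc1ccc(OC)cc1)[C@@H](C)[C@H](O[Si](C)(C)C(C)(C)C)CCCCC[C@@H](C)O[Si](C)(C)C(C)(C)C | intermediate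
66 | C5–C50 ynone (C19 ketone) | CC(C)(C)C(=O)OCC[C@H](O[Si](C)(C)C(C)(C)C)C[C@@H](O[Si](C)(C)C(C)(C)C)C[C@H](OC1(C)C)C[C@@H](O1)C[C@H](O[Si](C)(C)C(C)(C)C)C[C@@H](O[Si](C)(C)C(C)(C)C)[C@@H](C)C(=O)C#CC[C@H](O[Si](C)(C)C(C)(C)C)CCC[C@H](O[Si](C)(C)C(C)(C)C)CCC[C@H](O[Si](C)(C)C(C)(C)C)CCCCCC/C=C\C[C@H](OCc1ccc(OC)cc1)[C@@H](C)[C@H](O[Si](C)(C)C(C)(C)C)CCCCC[C@@H](C)O[Si](C)(C)C(C)(C)C | intermediate
67 | C5–C50 (19S)-propargylic alcohol | CC(C)(C)C(=O)OCC[C@H](O[Si](C)(C)C(C)(C)C)C[C@@H](O[Si](C)(C)C(C)(C)C)C[C@H](OC1(C)C)C[C@@H](O1)C[C@H](O[Si](C)(C)C(C)(C)C)C[C@@H](O[Si](C)(C)C(C)(C)C)[C@@H](C)[C@H](O)C#CC[C@H](O[Si](C)(C)C(C)(C)C)CCC[C@H](O[Si](C)(C)C(C)(C)C)CCC[C@H](O[Si](C)(C)C(C)(C)C)CCCCCC/C=C\C[C@H](OCc1ccc(OC)cc1)[C@@H](C)[C@H](O[Si](C)(C)C(C)(C)C)CCCCC[C@@H](C)O[Si](C)(C)C(C)(C)C | intermediate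
68 | C5–C50 (20Z)-allylic alcohol (19-OH) | CC(C)(C)C(=O)OCC[C@H](O[Si](C)(C)C(C)(C)C)C[C@@H](O[Si](C)(C)C(C)(C)C)C[C@H](OC1(C)C)C[C@@H](O1)C[C@H](O[Si](C)(C)C(C)(C)C)C[C@@H](O[Si](C)(C)C(C)(C)C)[C@@H](C)[C@H](O)/C=C\C[C@H](O[Si](C)(C)C(C)(C)C)CCC[C@H](O[Si](C)(C)C(C)(C)C)CCC[C@H](O[Si](C)(C)C(C)(C)C)CCCCCC/C=C\C[C@H](OCc1ccc(OC)cc1)[C@@H](C)[C@H](O[Si](C)(C)C(C)(C)C)CCCCC[C@@H](C)O[Si](C)(C)C(C)(C)C | intermediate
69 | C19 TBS ether (5-OPiv, 41-OPMB) | CC(C)(C)C(=O)OCC[C@H](O[Si](C)(C)C(C)(C)C)C[C@@H](O[Si](C)(C)C(C)(C)C)C[C@H](OC1(C)C)C[C@@H](O1)C[C@H](O[Si](C)(C)C(C)(C)C)C[C@@H](O[Si](C)(C)C(C)(C)C)[C@@H](C)[C@H](O[Si](C)(C)C(C)(C)C)/C=C\C[C@H](O[Si](C)(C)C(C)(C)C)CCC[C@H](O[Si](C)(C)C(C)(C)C)CCC[C@H](O[Si](C)(C)C(C)(C)C)CCCCCC/C=C\C[C@H](OCc1ccc(OC)cc1)[C@@H](C)[C@H](O[Si](C)(C)C(C)(C)C)CCCCC[C@@H](C)O[Si](C)(C)C(C)(C)C | intermediate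
70 | C5 alcohol | OCC[C@H](O[Si](C)(C)C(C)(C)C)C[C@@H](O[Si](C)(C)C(C)(C)C)C[C@H](OC1(C)C)C[C@@H](O1)C[C@H](O[Si](C)(C)C(C)(C)C)C[C@@H](O[Si](C)(C)C(C)(C)C)[C@@H](C)[C@H](O[Si](C)(C)C(C)(C)C)/C=C\C[C@H](O[Si](C)(C)C(C)(C)C)CCC[C@H](O[Si](C)(C)C(C)(C)C)CCC[C@H](O[Si](C)(C)C(C)(C)C)CCCCCC/C=C\C[C@H](OCc1ccc(OC)cc1)[C@@H](C)[C@H](O[Si](C)(C)C(C)(C)C)CCCCC[C@@H](C)O[Si](C)(C)C(C)(C)C | intermediate
71 | C5 aldehyde | O=CC[C@H](O[Si](C)(C)C(C)(C)C)C[C@@H](O[Si](C)(C)C(C)(C)C)C[C@H](OC1(C)C)C[C@@H](O1)C[C@H](O[Si](C)(C)C(C)(C)C)C[C@@H](O[Si](C)(C)C(C)(C)C)[C@@H](C)[C@H](O[Si](C)(C)C(C)(C)C)/C=C\C[C@H](O[Si](C)(C)C(C)(C)C)CCC[C@H](O[Si](C)(C)C(C)(C)C)CCC[C@H](O[Si](C)(C)C(C)(C)C)CCCCCC/C=C\C[C@H](OCc1ccc(OC)cc1)[C@@H](C)[C@H](O[Si](C)(C)C(C)(C)C)CCCCC[C@@H](C)O[Si](C)(C)C(C)(C)C | intermediate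
72 | C3–C50 ethyl (Z)-enoate | CCOC(=O)/C(C)=C\C[C@H](O[Si](C)(C)C(C)(C)C)C[C@@H](O[Si](C)(C)C(C)(C)C)C[C@H](OC1(C)C)C[C@@H](O1)C[C@H](O[Si](C)(C)C(C)(C)C)C[C@@H](O[Si](C)(C)C(C)(C)C)[C@@H](C)[C@H](O[Si](C)(C)C(C)(C)C)/C=C\C[C@H](O[Si](C)(C)C(C)(C)C)CCC[C@H](O[Si](C)(C)C(C)(C)C)CCC[C@H](O[Si](C)(C)C(C)(C)C)CCCCCC/C=C\C[C@H](OCc1ccc(OC)cc1)[C@@H](C)[C@H](O[Si](C)(C)C(C)(C)C)CCCCC[C@@H](C)O[Si](C)(C)C(C)(C)C | intermediate
73 | C3–C50 (Z)-allylic alcohol | OC/C(C)=C\C[C@H](O[Si](C)(C)C(C)(C)C)C[C@@H](O[Si](C)(C)C(C)(C)C)C[C@H](OC1(C)C)C[C@@H](O1)C[C@H](O[Si](C)(C)C(C)(C)C)C[C@@H](O[Si](C)(C)C(C)(C)C)[C@@H](C)[C@H](O[Si](C)(C)C(C)(C)C)/C=C\C[C@H](O[Si](C)(C)C(C)(C)C)CCC[C@H](O[Si](C)(C)C(C)(C)C)CCC[C@H](O[Si](C)(C)C(C)(C)C)CCCCCC/C=C\C[C@H](OCc1ccc(OC)cc1)[C@@H](C)[C@H](O[Si](C)(C)C(C)(C)C)CCCCC[C@@H](C)O[Si](C)(C)C(C)(C)C | intermediate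
74 | C3–C50 (Z)-enal | O=C/C(C)=C\C[C@H](O[Si](C)(C)C(C)(C)C)C[C@@H](O[Si](C)(C)C(C)(C)C)C[C@H](OC1(C)C)C[C@@H](O1)C[C@H](O[Si](C)(C)C(C)(C)C)C[C@@H](O[Si](C)(C)C(C)(C)C)[C@@H](C)[C@H](O[Si](C)(C)C(C)(C)C)/C=C\C[C@H](O[Si](C)(C)C(C)(C)C)CCC[C@H](O[Si](C)(C)C(C)(C)C)CCC[C@H](O[Si](C)(C)C(C)(C)C)CCCCCC/C=C\C[C@H](OCc1ccc(OC)cc1)[C@@H](C)[C@H](O[Si](C)(C)C(C)(C)C)CCCCC[C@@H](C)O[Si](C)(C)C(C)(C)C | intermediate
75 | C1–C50 methyl (2E,4Z)-dienoate (41-OPMB) | COC(=O)/C=C/C(C)=C\C[C@H](O[Si](C)(C)C(C)(C)C)C[C@@H](O[Si](C)(C)C(C)(C)C)C[C@H](OC1(C)C)C[C@@H](O1)C[C@H](O[Si](C)(C)C(C)(C)C)C[C@@H](O[Si](C)(C)C(C)(C)C)[C@@H](C)[C@H](O[Si](C)(C)C(C)(C)C)/C=C\C[C@H](O[Si](C)(C)C(C)(C)C)CCC[C@H](O[Si](C)(C)C(C)(C)C)CCC[C@H](O[Si](C)(C)C(C)(C)C)CCCCCC/C=C\C[C@H](OCc1ccc(OC)cc1)[C@@H](C)[C@H](O[Si](C)(C)C(C)(C)C)CCCCC[C@@H](C)O[Si](C)(C)C(C)(C)C | intermediate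
76 | C41 alcohol (methyl ester) | COC(=O)/C=C/C(C)=C\C[C@H](O[Si](C)(C)C(C)(C)C)C[C@@H](O[Si](C)(C)C(C)(C)C)C[C@H](OC1(C)C)C[C@@H](O1)C[C@H](O[Si](C)(C)C(C)(C)C)C[C@@H](O[Si](C)(C)C(C)(C)C)[C@@H](C)[C@H](O[Si](C)(C)C(C)(C)C)/C=C\C[C@H](O[Si](C)(C)C(C)(C)C)CCC[C@H](O[Si](C)(C)C(C)(C)C)CCC[C@H](O[Si](C)(C)C(C)(C)C)CCCCCC/C=C\C[C@H](O)[C@@H](C)[C@H](O[Si](C)(C)C(C)(C)C)CCCCC[C@@H](C)O[Si](C)(C)C(C)(C)C | intermediate
77 | seco acid (41-OH, C1 acid) | OC(=O)/C=C/C(C)=C\C[C@H](O[Si](C)(C)C(C)(C)C)C[C@@H](O[Si](C)(C)C(C)(C)C)C[C@H](OC1(C)C)C[C@@H](O1)C[C@H](O[Si](C)(C)C(C)(C)C)C[C@@H](O[Si](C)(C)C(C)(C)C)[C@@H](C)[C@H](O[Si](C)(C)C(C)(C)C)/C=C\C[C@H](O[Si](C)(C)C(C)(C)C)CCC[C@H](O[Si](C)(C)C(C)(C)C)CCC[C@H](O[Si](C)(C)C(C)(C)C)CCCCCC/C=C\C[C@H](O)[C@@H](C)[C@H](O[Si](C)(C)C(C)(C)C)CCCCC[C@@H](C)O[Si](C)(C)C(C)(C)C | intermediate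
78 | 2,4,6-trichlorobenzoic mixed anhydride of 77 | Clc1cc(Cl)c(c(Cl)c1)C(=O)OC(=O)/C=C/C(C)=C\C[C@H](O[Si](C)(C)C(C)(C)C)C[C@@H](O[Si](C)(C)C(C)(C)C)C[C@H](OC1(C)C)C[C@@H](O1)C[C@H](O[Si](C)(C)C(C)(C)C)C[C@@H](O[Si](C)(C)C(C)(C)C)[C@@H](C)[C@H](O[Si](C)(C)C(C)(C)C)/C=C\C[C@H](O[Si](C)(C)C(C)(C)C)CCC[C@H](O[Si](C)(C)C(C)(C)C)CCC[C@H](O[Si](C)(C)C(C)(C)C)CCCCCC/C=C\C[C@H](O)[C@@H](C)[C@H](O[Si](C)(C)C(C)(C)C)CCCCC[C@@H](C)O[Si](C)(C)C(C)(C)C | intermediate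
79 | protected macrolactone (7,9,15,17,19,23,27,31,43,49-deca-OTBS; 11,13-acetonide) | CC1=C/C[C@H](O[Si](C)(C)C(C)(C)C)C[C@@H](O[Si](C)(C)C(C)(C)C)C[C@H](OC2(C)C)C[C@@H](O2)C[C@H](O[Si](C)(C)C(C)(C)C)C[C@@H](O[Si](C)(C)C(C)(C)C)[C@@H](C)[C@H](O[Si](C)(C)C(C)(C)C)/C=C\C[C@H](O[Si](C)(C)C(C)(C)C)CCC[C@H](O[Si](C)(C)C(C)(C)C)CCC[C@H](O[Si](C)(C)C(C)(C)C)CCCCCC/C=C\C[C@@H]([C@@H](C)[C@H](O[Si](C)(C)C(C)(C)C)CCCCC[C@@H](C)O[Si](C)(C)C(C)(C)C)OC(=O)\C=C\1 | intermediate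
80 | CNP0071908.1 | CC1=C/C[C@H](O)C[C@@H](O)C[C@H](O)C[C@@H](O)C[C@H](O)C[C@@H](O)[C@@H](C)[C@H](O)/C=C\C[C@H](O)CCC[C@H](O)CCC[C@H](O)CCCCCC/C=C\C[C@@H]([C@@H](C)[C@H](O)CCCCC[C@@H](C)O)OC(=O)\C=C\1 | target

**Totals and risks**

Total step count: 57. Longest linear sequence: 31 steps (steps 1–16, then 43–57, from propane-1,3-diol).

Step 34 (ketoreductase dynamic reductive kinetic resolution) may fail if no enzyme in the panel gives the (2R,3S) isomer cleanly on this substrate. The fallback sets out from aldehyde 47 and comes back at Weinreb amide 53. A chiral-phosphoric-acid-catalysed crotylboration with (Z)-crotylboronic acid pinacol ester ((R)-TRIP, toluene, −30 °C; chair transition state gives syn) would give (3S,4S)-1-[(4-methoxybenzyl)oxy]-4-methylhex-5-en-3-ol F1. Oxidative cleavage of the vinyl group (OsO4 cat., NaIO4, 2,6-lutidine) would give (2R,3S)-3-hydroxy-5-[(4-methoxybenzyl)oxy]-2-methylpentanal F2. Pinnick oxidation (NaClO2, NaH2PO4, 2-methylbut-2-ene) would give (2R,3S)-3-hydroxy-5-[(4-methoxybenzyl)oxy]-2-methylpentanoic acid F3, and carbodiimide coupling with N,O-dimethylhydroxylamine gives 53.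

Step 14 (catalytic crotylboration) may give insufficient facial selectivity on this chiral aliphatic β-silyloxy aldehyde. The fallback sets out from alcohol 22 and comes back at 25. It replaces oxidation plus boron chemistry by an iridium-catalysed transfer-hydrogenative anti-crotylation of 22 itself ([Ir(cod)Cl]2, (S)-SEGPHOS, 4-cyano-3-nitrobenzoic acid, Cs2CO3, but-3-en-2-yl acetate, THF, 90 °C), which forms 25 directly; no compound outside the list is formed (F0).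

Step 56 (macrolactonisation) may suffer from oligomerisation or from isomerisation of the activated (2E,4Z)-dienoate. The fallback sets out from enal 74 and comes back at macrolactone 79, closing the ring by C=C formation instead of C–O formation. DDQ removes the PMB group to give the C41 hydroxy (Z)-enal F4. Esterification with diethylphosphonoacetic acid (DCC, DMAP) gives the C41 diethylphosphonoacetate (Z)-enal F5. Intramolecular Horner–Wadsworth–Emmons reaction (LiCl, i-Pr2NEt, MeCN, high dilution) forms C2=C3 (E) and gives 79.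

**Further compounds**

F1 | step 34 | (3S,4S)-1-[(4-methoxybenzyl)oxy]-4-methylhex-5-en-3-ol | COc1ccc(COCC[C@H](O)[C@@H](C)C=C)cc1
F2 | step 34 | (2R,3S)-3-hydroxy-5-[(4-methoxybenzyl)oxy]-2-methylpentanal | COc1ccc(COCC[C@H](O)[C@@H](C)C=O)cc1
F3 | step 34 | (2R,3S)-3-hydroxy-5-[(4-methoxybenzyl)oxy]-2-methylpentanoic acid | COc1ccc(COCC[C@H](O)[C@@H](C)C(O)=O)cc1
F0 | step 14 | none | none
F4 | step 56 | C41 hydroxy (Z)-enal (74 without PMB) | O=C/C(C)=C\C[C@H](O[Si](C)(C)C(C)(C)C)C[C@@H](O[Si](C)(C)C(C)(C)C)C[C@H](OC1(C)C)C[C@@H](O1)C[C@H](O[Si](C)(C)C(C)(C)C)C[C@@H](O[Si](C)(C)C(C)(C)C)[C@@H](C)[C@H](O[Si](C)(C)C(C)(C)C)/C=C\C[C@H](O[Si](C)(C)C(C)(C)C)CCC[C@H](O[Si](C)(C)C(C)(C)C)CCC[C@H](O[Si](C)(C)C(C)(C)C)CCCCCC/C=C\C[C@H](O)[C@@H](C)[C@H](O[Si](C)(C)C(C)(C)C)CCCCC[C@@H](C)O[Si](C)(C)C(C)(C)C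
F5 | step 56 | C41 diethylphosphonoacetate (Z)-enal | O=C/C(C)=C\C[C@H](O[Si](C)(C)C(C)(C)C)C[C@@H](O[Si](C)(C)C(C)(C)C)C[C@H](OC1(C)C)C[C@@H](O1)C[C@H](O[Si](C)(C)C(C)(C)C)C[C@@H](O[Si](C)(C)C(C)(C)C)[C@@H](C)[C@H](O[Si](C)(C)C(C)(C)C)/C=C\C[C@H](O[Si](C)(C)C(C)(C)C)CCC[C@H](O[Si](C)(C)C(C)(C)C)CCC[C@H](O[Si](C)(C)C(C)(C)C)CCCCCC/C=C\C[C@H](OC(=O)CP(=O)(OCC)OCC)[C@@H](C)[C@H](O[Si](C)(C)C(C)(C)C)CCCCC[C@@H](C)O[Si](C)(C)C(C)(C)C
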